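## Retrosynthetic overview

1. Target ⇒ C14 acetylation, tartrate-controlled epoxidation of the ring-trans C1=C10 allylic alcohol, and Mitsunobu esterification at C8 (inversion) with a (2R,3S)-epoxy acid made from tiglyl alcohol.
2. α-Methylene lactone ⇒ epoxy phosphonoacetate: intramolecular SN2 opening at C7, then Horner–Wadsworth–Emmons methylenation ⇒ syn epoxy alcohol ⇒ catalytic asymmetric epoxidation and chelation-controlled reduction of an achiral cyclodecatrienone.
3. Ten-membered ring ⇒ anionic acetylenic oxy-Cope ring expansion of a 1-ethynyl-6-alkenylcyclohexenol (cleaves C1–C6, forms C8–C9).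
4. Cyclohexenone ⇒ Birch dearomatisation of 3-methylanisole: the arene supplies C1–C6 and C15, and its 1,3-pattern fixes the C6 oxygen and the C4 methyl.
5. Ring order: arene → cyclohexenone → cyclodecatriene → C7/C8 oxirane (temporary) → γ-lactone → C1/C10 oxirane (last); the side-chain oxirane is made separately.

Convention: atom labels C1–C15 are germacrane labels (C6 = lactone O-carbon, C7 = ring-fusion CH, C8 = ester carbon, C1/C10 = ring epoxide, C11–C13 = lactone carbons, C14 = CH2O, C15 = ring methyl); all starting materials and named reagents are taken as commercial.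

## Route

Step 1
Reactants: 1 3-methylanisole
Product: 3 3-methylcyclohex-2-en-1-one, via dihydroanisole 2 (not isolated)
Conditions: Li, NH3 (l), t-BuOH, THF, −78 to −33 °C; then 2 M HCl, THF, 25 °C
Reagents that add atoms: water, O
Why: Birch reduction leaves the methoxy- and methyl-bearing carbons sp2, so enol-ether hydrolysis and conjugation give one enone in which the arene pattern has become the C6 carbonyl and the C4 methyl; no stereocentre is formed.

Step 2
Reactants: 4 2-bromoprop-2-en-1-ol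
Product: 5 (2-bromoallyloxy)(tert-butyl)dimethylsilane
Conditions: t-BuMe2SiCl, imidazole, CH2Cl2, 25 °C
Reagents that add atoms: tert-butyldimethylsilyl chloride, CC(C)(C)[Si](C)(C)Cl
Why: Standard silyl protection of the primary allylic alcohol (future C14–O) so that it survives amide bases, the acetylide and hydride.

Step 3
Reactants: 3 3-methylcyclohex-2-en-1-one; 5 (2-bromoallyloxy)(tert-butyl)dimethylsilane
Product: 7 racemic 6-[3-(tert-butyldimethylsilyloxy)prop-1-en-2-yl]-3-methylcyclohex-2-en-1-one, via chlorozinc dienolate 6 (not isolated)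
Conditions: LiN(iPr)2, THF, −78 °C; ZnCl2; then 5, Pd2(dba)3 (2.5 mol %), P(t-Bu)3 (10 mol %), THF, 25 to 50 °C
Reagents that add atoms: none
Why: Kinetic α′-deprotonation gives the cross-conjugated dienolate, and Negishi-type palladium-catalysed α-alkenylation with the vinyl bromide forms C1–C10; the new stereocentre is racemic and is erased in step 5.

Step 4
Reactants: 7 racemic 6-[3-(tert-butyldimethylsilyloxy)prop-1-en-2-yl]-3-methylcyclohex-2-en-1-one
Product: 8 racemic 1-ethynyl-6-[3-(tert-butyldimethylsilyloxy)prop-1-en-2-yl]-3-methylcyclohex-2-en-1-ol (both carbinol epimers)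
Conditions: HC≡CMgBr, CeCl3, THF, −78 to 0 °C; aq NH4Cl
Reagents that add atoms: ethynylmagnesium bromide, C#C[Mg]Br
Why: Cerium-mediated 1,2-addition of the acetylide (no enolisation, no 1,4-addition) installs C7 and C8; both epimers are usable because the next step destroys both stereocentres.

Step 5
Reactants: 8 racemic 1-ethynyl-6-[3-(tert-butyldimethylsilyloxy)prop-1-en-2-yl]-3-methylcyclohex-2-en-1-ol
Product: 10 (2Z,5Z,9Z)-5-[(tert-butyldimethylsilyloxy)methyl]-9-methylcyclodeca-2,5,9-trien-1-one, via potassium allenolate 9 (not isolated)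
Conditions: KN(SiMe3)2 (1.05 equiv), 18-crown-6, THF, 0 to 40 °C; then aq NH4Cl
Reagents that add atoms: none
Why: Anionic acetylenic oxy-Cope ([3,3]) through a chair with the alkenyl group equatorial cleaves C1–C6, forms C8–C9 and gives the ring-trans C1=C10 olefin (Z only by CIP priority of CH2OSi), while the former cyclohexene bond stays cis and allenolate protonation gives the cis C7=C8 enone; 10 is achiral, so the racemate converges.

Step 6
Reactants: 10 (2Z,5Z,9Z)-5-[(tert-butyldimethylsilyloxy)methyl]-9-methylcyclodeca-2,5,9-trien-1-one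
Product: 11 (7S,8S)-cis-7,8-epoxide of 10
Conditions: 9-amino-9-deoxy-epi-quinine (10 mol %), CF3CO2H (20 mol %), 50% aq H2O2, dioxane, 35 °C
Reagents that add atoms: hydrogen peroxide, OO
Why: Iminium-catalysed asymmetric Weitz–Scheffer epoxidation attacks only the unhindered cis-disubstituted enone arm (the β-methyl arm and the isolated olefin are inert), and the cinchona amine sets C7 and C8 together (the quinidine-derived pseudoenantiomer gives the antipode).

Step 7
Reactants: 11 (7S,8S)-cis-7,8-epoxide of 10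
Product: 12 (6R,7R,8S)-epoxy alcohol (6-OH syn to the oxirane oxygen)
Conditions: Zn(BH4)2, Et2O, −20 °C; aq NH4Cl
Reagents that add atoms: none
Why: Chelation-controlled 1,2-reduction: zinc bridges the carbonyl and oxirane oxygens and hydride enters from the H7 side, giving the syn (erythro-type) epoxy alcohol and so the (6R) centre.

Step 8
Reactants: 12 (6R,7R,8S)-epoxy alcohol
Product: 13 (6R,7S,8S)-epoxy diethylphosphonoacetate
Conditions: (EtO)2P(O)CH2CO2H, DCC, DMAP (cat.), CH2Cl2, 0 to 25 °C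
Reagents that add atoms: diethylphosphonoacetic acid, CCOP(=O)(CC(=O)O)OCC
Why: Steglich esterification of the allylic alcohol brings in C11 and C12 on the C6 oxygen without touching a stereocentre (the C7 descriptor changes only by priority).

Step 9
Reactants: 13 (6R,7S,8S)-epoxy diethylphosphonoacetate
Product: 15 (6R,7R,8S)-8-hydroxy-14-(tert-butyldimethylsilyloxy)germacra-1(10),4,11(13)-trien-12,6-olide, via phosphono lactone 14 (not isolated)
Conditions: NaH (2.2 equiv), THF, 0 to 60 °C; then (CH2O)n, 0 to 25 °C; aq NH4Cl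
Reagents that add atoms: formaldehyde, C=O
Why: Proposed new method: the phosphonoacetate carbanion opens the neighbouring oxirane at C7 in a 5-exo SN2 attack (inversion at C7, trans-fused lactone, C8 alkoxide released) and the α-phosphono lactone anion is then methylenated by Horner–Wadsworth–Emmons reaction with formaldehyde; the closest known chemistry is the intermolecular opening of epoxides by phosphonoacetate anions to α-phosphono-γ-lactones followed by formaldehyde olefination.

Step 10
Reactants: 16 (E)-2-methylbut-2-en-1-ol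
Product: 17 [(2S,3S)-2,3-dimethyloxiran-2-yl]methanol
Conditions: Ti(OiPr)4 (10 mol %), L-(+)-diethyl tartrate (12 mol %), t-BuOOH, 4 Å sieves, CH2Cl2, −20 °C
Reagents that add atoms: tert-butyl hydroperoxide, CC(C)(C)OO
Why: Sharpless asymmetric epoxidation of an E-trisubstituted allylic alcohol; L-(+)-tartrate gives the (2S,3S)-epoxy alcohol with the two methyls cis.

Step 11
Reactants: 17 [(2S,3S)-2,3-dimethyloxiran-2-yl]methanol
Product: 18 (2R,3S)-2,3-dimethyloxirane-2-carboxylic acid
Conditions: RuCl3 (2 mol %), NaIO4, MeCN/EtOAc/H2O, 0 to 25 °C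
Reagents that add atoms: water, O; sodium periodate, [Na+].[O-]I(=O)(=O)=O
Why: Sharpless RuO4 oxidation takes the primary alcohol to the acid without opening the oxirane; the geometry is unchanged and C2 becomes R only by priority.

Step 12
Reactants: 15 (6R,7R,8S)-8-hydroxy-14-(tert-butyldimethylsilyloxy)germacra-1(10),4,11(13)-trien-12,6-olide; 18 (2R,3S)-2,3-dimethyloxirane-2-carboxylic acid
Product: 19 (6R,7R,8R)-14-(tert-butyldimethylsilyloxy)-8-[(2R,3S)-2,3-dimethyloxirane-2-carbonyloxy]germacra-1(10),4,11(13)-trien-12,6-olide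
Conditions: PPh3, DIAD, toluene, 0 to 25 °C
Reagents that add atoms: none
Why: Mitsunobu esterification: the carboxylate displaces the C8 oxyphosphonium by SN2, inverting C8 to the required (8R) ester, while the side-chain stereocentres come unchanged from 18.

Step 13
Reactants: 19 (6R,7R,8R)-14-(tert-butyldimethylsilyloxy)-8-[(2R,3S)-2,3-dimethyloxirane-2-carbonyloxy]germacra-1(10),4,11(13)-trien-12,6-olide
Product: 20 (6R,7R,8R)-14-hydroxy-8-[(2R,3S)-2,3-dimethyloxirane-2-carbonyloxy]germacra-1(10),4,11(13)-trien-12,6-olide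
Conditions: HF·pyridine, pyridine, THF, 0 to 25 °C
Reagents that add atoms: none
Why: Buffered fluoride removes the primary silyl ether without touching the oxirane ester, the lactone or the olefins.

Step 14
Reactants: 20 (6R,7R,8R)-14-hydroxy-8-[(2R,3S)-2,3-dimethyloxirane-2-carbonyloxy]germacra-1(10),4,11(13)-trien-12,6-olide
Product: 21 (1R,6R,7R,8R,10S)-1,10-epoxy-14-hydroxy-8-[(2R,3S)-2,3-dimethyloxirane-2-carbonyloxy]germacra-4,11(13)-dien-12,6-olide
Conditions: Ti(OiPr)4, L-(+)-diethyl tartrate, t-BuOOH, 4 Å sieves, CH2Cl2, −20 °C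
Reagents that add atoms: tert-butyl hydroperoxide, CC(C)(C)OO
Why: Sharpless asymmetric epoxidation: only C1=C10 is an allylic-alcohol olefin, L-(+)-tartrate delivers oxygen to the face that gives (1R,10S), and this is expected to be the exposed outer face of the ring-trans olefin (matched), giving the trans-oxirane.

Step 15
Reactants: 21 (1R,6R,7R,8R,10S)-1,10-epoxy-14-hydroxy-8-[(2R,3S)-2,3-dimethyloxirane-2-carbonyloxy]germacra-4,11(13)-dien-12,6-olide
Product: 22 (1R,6R,7R,8R,10S)-14-acetoxy-1,10-epoxy-8-[(2R,3S)-2,3-dimethyloxirane-2-carbonyloxy]germacra-4,11(13)-dien-12,6-olide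
Conditions: Ac2O, pyridine, DMAP (cat.), CH2Cl2, 0 °C
Reagents that add atoms: acetic anhydride, CC(=O)OC(C)=O
Why: Acylation of the only free (primary) hydroxyl gives the target; no stereocentre is involved.

## Compound list

1 | 3-methylanisole | COc1cccc(C)c1 | starting material
2 | 1-methoxy-5-methylcyclohexa-1,4-diene | COC1=CCC=C(C)C1 | intermediate
3 | 3-methylcyclohex-2-en-1-one | CC1=CC(=O)CCC1 | intermediate
4 | 2-bromoprop-2-en-1-ol | OCC(Br)=C | starting material
5 | (2-bromoallyloxy)(tert-butyl)dimethylsilane | C=C(Br)CO[Si](C)(C)C(C)(C)C | intermediate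
6 | chlorozinc 5-methylcyclohexa-1,5-dien-1-olate | CC1=CC(O[Zn]Cl)=CCC1 | intermediate
7 | racemic 6-[3-(tert-butyldimethylsilyloxy)prop-1-en-2-yl]-3-methylcyclohex-2-en-1-one | CC1=CC(=O)C(CC1)C(=C)CO[Si](C)(C)C(C)(C)C | intermediate
8 | racemic 1-ethynyl-6-[3-(tert-butyldimethylsilyloxy)prop-1-en-2-yl]-3-methylcyclohex-2-en-1-ol, both carbinol epimers | CC1=CC(O)(C#C)C(CC1)C(=C)CO[Si](C)(C)C(C)(C)C | intermediate
9 | potassium allenolate of 10 (C6 O–, C6=C7=C8; ring-trans C1=C10; 4Z) | [K+].[O-]C1=C=CC/C(CO[Si](C)(C)C(C)(C)C)=C/CC/C(C)=C\1 | intermediate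
10 | (2Z,5Z,9Z)-5-[(tert-butyldimethylsilyloxy)methyl]-9-methylcyclodeca-2,5,9-trien-1-one (ring bonds trans at the 5,6-olefin; achiral) | O=C1/C=C\C/C(CO[Si](C)(C)C(C)(C)C)=C/CC/C(C)=C\1 | intermediate
11 | (7S,8S)-cis-7,8-epoxide of 10 (C6 ketone, 4Z, ring-trans C1=C10, 14-OTBS) | O=C1/C=C(/C)CC/C=C(\CO[Si](C)(C)C(C)(C)C)C[C@H](O2)[C@@H]12 | intermediate
12 | (6R,7R,8S)-epoxy alcohol, 6-OH syn to the oxirane oxygen | O[C@@H]1/C=C(/C)CC/C=C(\CO[Si](C)(C)C(C)(C)C)C[C@H](O2)[C@@H]12 | intermediate
13 | (6R,7S,8S)-diethylphosphonoacetate ester of 12 | CCOP(=O)(OCC)CC(=O)O[C@@H]1/C=C(/C)CC/C=C(\CO[Si](C)(C)C(C)(C)C)C[C@H](O2)[C@@H]12 | intermediate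
14 | (6R,7R,8S)-α-(diethoxyphosphoryl) trans-fused lactone with free 8-OH, C11 epimers (sodium salt in the flask) | CCOP(=O)(OCC)C1C(=O)O[C@@H]2/C=C(/C)CC/C=C(\CO[Si](C)(C)C(C)(C)C)C[C@H](O)[C@@H]12 | intermediate
15 | (6R,7R,8S)-8-hydroxy-14-(tert-butyldimethylsilyloxy)germacra-1(10),4,11(13)-trien-12,6-olide (4Z; ring-trans C1=C10) | C=C1C(=O)O[C@@H]2/C=C(/C)CC/C=C(\CO[Si](C)(C)C(C)(C)C)C[C@H](O)[C@@H]12 | intermediate
16 | (E)-2-methylbut-2-en-1-ol | C/C=C(\C)CO | starting material
17 | [(2S,3S)-2,3-dimethyloxiran-2-yl]methanol | OC[C@]1(C)O[C@H]1C | intermediate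
18 | (2R,3S)-2,3-dimethyloxirane-2-carboxylic acid | OC(=O)[C@]1(C)O[C@H]1C | intermediate
19 | (6R,7R,8R)-14-(tert-butyldimethylsilyloxy)-8-[(2R,3S)-2,3-dimethyloxirane-2-carbonyloxy]germacra-1(10),4,11(13)-trien-12,6-olide | C=C1C(=O)O[C@@H]2/C=C(/C)CC/C=C(\CO[Si](C)(C)C(C)(C)C)C[C@@H](OC(=O)[C@]3(C)O[C@H]3C)[C@@H]12 | intermediate
20 | (6R,7R,8R)-14-hydroxy-8-[(2R,3S)-2,3-dimethyloxirane-2-carbonyloxy]germacra-1(10),4,11(13)-trien-12,6-olide | C=C1C(=O)O[C@@H]2/C=C(/C)CC/C=C(\CO)C[C@@H](OC(=O)[C@]3(C)O[C@H]3C)[C@@H]12 | intermediate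
21 | (1R,6R,7R,8R,10S)-1,10-epoxy-14-hydroxy-8-[(2R,3S)-2,3-dimethyloxirane-2-carbonyloxy]germacra-4,11(13)-dien-12,6-olide | C=C1C(=O)O[C@@H]2/C=C(/C)CC[C@H]3O[C@]3(CO)C[C@@H](OC(=O)[C@]3(C)O[C@H]3C)[C@@H]12 | intermediate
22 | (1R,6R,7R,8R,10S)-14-acetoxy-1,10-epoxy-8-[(2R,3S)-2,3-dimethyloxirane-2-carbonyloxy]germacra-4,11(13)-dien-12,6-olide (4Z) | C=C1C(=O)O[C@@H]2/C=C(/C)CC[C@H]3O[C@]3(COC(C)=O)C[C@@H](OC(=O)[C@]3(C)O[C@H]3C)[C@@H]12 | target

## Step count and weakest steps

Total: 15 steps. Longest linear sequence: 12 steps (1, 3–9, 12–15, from 3-methylanisole).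

**Step 5 (acetylenic oxy-Cope).** The ring expansion of a terminal-alkyne carbinol may be slow, or may give the C7=C8 enone as a geometric mixture. The fallback sets out from 7 and comes back at 10. H2C=CHMgBr with CeCl3 adds to 7 to give the racemic divinyl carbinol F1 (mainly the trans-dialkenyl isomer). KH and 18-crown-6 in THF then trigger the classical anionic oxy-Cope, and Me3SiCl traps the ten-membered enolate as the trimethylsilyl enol ether F2. Saegusa–Ito dehydrogenation with Pd(OAc)2 in MeCN introduces the C7=C8 double bond and gives 10.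

**Step 9 (epoxide-opening lactonisation and methylenation).** The stabilised phosphonate carbanion may be too weak a nucleophile, or may attack C8 instead. The fallback sets out from 12 and comes back at 15. Acetylation of 12 (Ac2O, pyridine) gives the acetate F3. Its more nucleophilic ester enolate (LiN(SiMe3)2, THF, −78 to 0 °C) opens the oxirane at C7 to the unsubstituted trans-lactone F4. The lithium enolate of F4 (LiN(iPr)2, 2.2 equiv) reacts with dimethylmethyleneammonium iodide to give the Mannich base F5. Quaternisation with MeI and elimination with NaHCO3 then deliver 15.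

**Step 12 (Mitsunobu inversion).** The hindered C8 alcohol may eliminate instead of being displaced. The fallback sets out from 15 and comes back at 19. Dess–Martin periodinane oxidises 15 to the C8 ketone F6. NaBH4 with CeCl3 in MeOH at −78 °C adds hydride from the face of H7 to give the 8β-alcohol F7. Yamaguchi esterification of F7 with 18 (2,4,6-trichlorobenzoyl chloride, Et3N, then DMAP) gives 19 with retention.

Further compounds
F1 | step 5 | racemic 1-ethenyl-6-[3-(tert-butyldimethylsilyloxy)prop-1-en-2-yl]-3-methylcyclohex-2-en-1-ol | CC1=CC(O)(C=C)C(CC1)C(=C)CO[Si](C)(C)C(C)(C)C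
F2 | step 5 | trimethylsilyl enol ether of 5-[(tert-butyldimethylsilyloxy)methyl]-9-methylcyclodeca-5,9-dien-1-one (C6=C7 enol ether; ring-trans C1=C10; 4Z) | C[Si](C)(C)O/C1=C\CC/C(CO[Si](C)(C)C(C)(C)C)=C/CC/C(C)=C\1
F3 | step 9 | (6R,7S,8S)-acetate of epoxy alcohol 12 | CC(=O)O[C@@H]1/C=C(/C)CC/C=C(\CO[Si](C)(C)C(C)(C)C)C[C@H](O2)[C@@H]12
F4 | step 9 | (6R,7R,8S)-8-hydroxy-14-(tert-butyldimethylsilyloxy)-13-norgermacra-1(10),4-dien-12,6-olide (C11 is CH2) | C1C(=O)O[C@@H]2/C=C(/C)CC/C=C(\CO[Si](C)(C)C(C)(C)C)C[C@H](O)[C@@H]12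
F5 | step 9 | (6R,7R,8S)-13-(dimethylamino)-8-hydroxy-14-(tert-butyldimethylsilyloxy)germacra-1(10),4-dien-12,6-olide, C11 epimers | CN(C)CC1C(=O)O[C@@H]2/C=C(/C)CC/C=C(\CO[Si](C)(C)C(C)(C)C)C[C@H](O)[C@@H]12
F6 | step 12 | (6R,7S)-14-(tert-butyldimethylsilyloxy)-8-oxogermacra-1(10),4,11(13)-trien-12,6-olide | C=C1C(=O)O[C@@H]2/C=C(/C)CC/C=C(\CO[Si](C)(C)C(C)(C)C)CC(=O)[C@@H]12
F7 | step 12 | (6R,7R,8R)-8-hydroxy-14-(tert-butyldimethylsilyloxy)germacra-1(10),4,11(13)-trien-12,6-olide | C=C1C(=O)O[C@@H]2/C=C(/C)CC/C=C(\CO[Si](C)(C)C(C)(C)C)C[C@@H](O)[C@@H]12
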